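The pyrrole ring of 2,4,7-tribromo-3-chloro-1H-indole is cut at N1–C7a, the bond beside the C7 bromine, and the C2 bromine is traced back to a carboxyl group. A Hemetsberger thermolysis makes N1–C7a and closes the five-membered ring in one operation. Its precursor is a Z-2-azidoacrylate ester bearing a 2,5-dibromophenyl group at C3. After loss of dinitrogen the nitrogen can reach only one ortho C–H, because bromine occupies the second ortho carbon, so the aryl bromines become C4–Br and C7–Br. The ester left at C2 keeps electrophiles away from that position while chlorine is put on C3. It is then swapped for bromine by ipso-bromodecarboxylation.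

Key step: step 2

Remark on the chemistry: the target is planar and has no stereogenic element, so there is no enantiomer to select. The only stereochemical feature of the route is the Z alkene of 4, which holds the azide next to the arene.

Step 1
Reactants: 1 2,5-dibromobenzaldehyde; 2 methyl azidoacetate
Product: 4 methyl (2Z)-2-azido-3-(2,5-dibromophenyl)prop-2-enoate, via aldol adduct 3 (not isolated)
Conditions: NaOMe (4 equiv), 2 (4 equiv, handled as a solution), MeOH–THF, −15 to 0 °C; ice/aq NH4Cl
Reagents that add atoms: none
Why: Knoevenagel-type aldol condensation (first stage of the Hemetsberger–Knittel sequence), in which the azidoacetate enolate adds to the electron-poor aldehyde, aldolate 3 loses hydroxide by E1cB, the alkene settles as the Z isomer with the aryl group trans to the ester, methoxide matched to the methyl ester excludes transesterification, and the low temperature spares the azide.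

Step 2
Reactants: 4 methyl (2Z)-2-azido-3-(2,5-dibromophenyl)prop-2-enoate
Product: 6 methyl 4,7-dibromo-1H-indole-2-carboxylate, via 2H-azirine 5 (not isolated)
Conditions: slow addition of 4 in xylenes to refluxing xylenes (ca. 140 °C, final ca. 0.05 M), N2 atmosphere, vented
Reagents that add atoms: none
Why: At about 140 °C azide 4 loses N2 to give a singlet vinyl nitrene that equilibrates with 2H-azirine 5, so the azirine is a reservoir and not a dead end. The nitrene nitrogen, the Cα=Cβ bond and the adjacent C1=C6 bond of the arene form a five-atom, six-electron array that electrocyclises to a 7aH-indole, and a suprafacial [1,5]-hydrogen shift from C7a to N1 restores aromaticity. This is the Hemetsberger–Knittel indole synthesis, whose closest general class is intramolecular nitrene C(sp2)–H amination. One ring is closed, the five-membered pyrrole, by N1–C7a bond formation in a formally 5-endo-trig mode that is open because the process is pericyclic. No stereocentre is created, and the racemic centre of 5 is erased when the azirine reopens. The step needs site selectivity between the two ortho carbons, secured by the bromine on one of them and by the Z geometry that places N beside the arene, and it needs intramolecular closure to beat bimolecular decay, secured by slow addition into hot dilute solvent.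

Step 3
Reactants: 6 methyl 4,7-dibromo-1H-indole-2-carboxylate
Product: 7 methyl 4,7-dibromo-3-chloro-1H-indole-2-carboxylate
Conditions: NCS (1.1 equiv), DMF, rt to 50 °C
Reagents that add atoms: N-chlorosuccinimide, O=C1CCC(=O)N1Cl
Why: Electrophilic aromatic substitution at the only pyrrole C–H, since C3 remains the most nucleophilic carbon of an indole-2-carboxylate, C2 is occupied by an ester that (unlike the free acid) cannot be lost as CO2, C5 and C6 lie on a ring deactivated by two bromines, and C3 halogenation of 4-haloindole-2-carboxylates with N-halosuccinimides is established.

Step 4
Reactants: 7 methyl 4,7-dibromo-3-chloro-1H-indole-2-carboxylate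
Product: 9 4,7-dibromo-3-chloro-1H-indole-2-carboxylic acid, via lithium carboxylate 8 (not isolated)
Conditions: LiOH·H2O (3 equiv), THF–MeOH–H2O, rt to 40 °C; then 1 M HCl to pH 2
Reagents that add atoms: lithium hydroxide, [Li+].[OH-]
Why: Ordinary BAc2 ester saponification, in which the C–Br and C–Cl bonds are safe because the indole, partly deprotonated at N–H under these conditions, is too electron-rich for addition–elimination by hydroxide.

Step 5
Reactants: 9 4,7-dibromo-3-chloro-1H-indole-2-carboxylic acid
Product: 10 2,4,7-tribromo-3-chloro-1H-indole
Conditions: NBS (1.05 equiv), LiOAc (0.2 equiv), dry DMF, 0 °C to rt, dark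
Reagents that add atoms: N-bromosuccinimide, O=C1CCC(=O)N1Br
Why: Hunsdiecker-type ipso-halodecarboxylation, a reaction type established for pyrrole-2- and indole-2-carboxylic acids with N-halosuccinimides, in which the carboxylate formed by acetate takes up Br+ at C2 (directly or by 1,2-shift from a reversibly formed C3 adduct), CO2 leaves as the electrofuge in place of a proton, the succinimide anion regenerates carboxylate, and no other position competes because C3 is filled and C5/C6 are deactivated.

Compound list
1 | 2,5-dibromobenzaldehyde | O=Cc1cc(Br)ccc1Br | starting material
2 | methyl azidoacetate | COC(=O)CN=[N+]=[N-] | starting material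
3 | methyl 2-azido-3-(2,5-dibromophenyl)-3-hydroxypropanoate (aldol adduct, racemic syn/anti mixture, not isolated) | COC(=O)C(N=[N+]=[N-])C(O)c1cc(Br)ccc1Br | intermediate
4 | methyl (2Z)-2-azido-3-(2,5-dibromophenyl)prop-2-enoate | COC(=O)/C(N=[N+]=[N-])=C/c1cc(Br)ccc1Br | intermediate
5 | methyl 2-(2,5-dibromophenyl)-2H-azirine-3-carboxylate (racemic, not isolated) | COC(=O)C1=NC1c1cc(Br)ccc1Br | intermediate
6 | methyl 4,7-dibromo-1H-indole-2-carboxylate | COC(=O)c1cc2c(Br)ccc(Br)c2[nH]1 | intermediate
7 | methyl 4,7-dibromo-3-chloro-1H-indole-2-carboxylate | COC(=O)c1[nH]c2c(Br)ccc(Br)c2c1Cl | intermediate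
8 | lithium 4,7-dibromo-3-chloro-1H-indole-2-carboxylate (not isolated) | [Li+].[O-]C(=O)c1[nH]c2c(Br)ccc(Br)c2c1Cl | intermediate
9 | 4,7-dibromo-3-chloro-1H-indole-2-carboxylic acid | OC(=O)c1[nH]c2c(Br)ccc(Br)c2c1Cl | intermediate
10 | 2,4,7-tribromo-3-chloro-1H-indole (achiral) | Clc1c(Br)[nH]c2c(Br)ccc(Br)c12 | target

Total step count: 5
Longest linear sequence: 5 steps (1 → 4 → 6 → 7 → 9 → 10)

Steps most likely to fail

**Step 5.**
- What may go wrong: bromonium may be taken up at C3 instead of C2, followed by halogen migration or exchange between C2 and C3. The intermediate indolenine may be oxidised by adventitious water. The electron-poor ring may be too slow to lose CO2. The acid- and light-sensitive 2,3-dihaloindole may also erode on work-up.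
- Fallback: it sets out from acid 9 and comes back to the route at target 10, and it separates loss of CO2 from bromination. Silver-catalysed protodecarboxylation (Ag2CO3 cat., AcOH cat., DMSO, 120 °C) should give 4,7-dibromo-3-chloro-1H-indole F1. Its single free pyrrole position, C2–H, is then brominated with NBS (1.0 equiv, THF, −20 to 0 °C, dark). This is the ordinary electrophilic substitution by which 3-haloindoles are turned into 2,3-dihaloindoles.

**Step 2.**
- What may go wrong: bimolecular decay of the nitrene/azirine pair (dimerisation, tar formation) may overtake closure onto an ortho carbon that is electron-poor and flanked by bromine. Gas evolution may be hard to control on scale.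
- Fallback: it gives up compounds 1–5, so it sets out from no numbered compound but from two purchased ones, and it comes back to the route at 6. The aryl–nitrogen bond is bought instead of made, and the ring is built by a Fischer indole synthesis.
- Sequence: (2,5-dibromophenyl)hydrazine F2 and methyl pyruvate F3 condense in MeOH with a trace of AcOH. This gives methyl 2-[2-(2,5-dibromophenyl)hydrazinylidene]propanoate F4 as an E/Z mixture. Heating F4 in polyphosphoric acid at about 100 °C triggers the [3,3]-shift of the ene-hydrazine.
- Regiochemistry: the shift can go only onto the one free ortho carbon, which gives the same 4,7-dibromo pattern and the same C2 ester.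

**Step 1.**
- What may go wrong: base-induced decay of the azidoacetate anion and cleavage of the ester by liberated hydroxide may outrun the dehydration, or the reaction may stall at the addition stage.
- Fallback: it sets out from 1 and 2 and comes back to the route at 4, and it separates C–C bond formation from alkene formation. The addition is run at −30 °C and quenched cold with AcOH so that adduct 3 is isolated. MsCl/Et3N in CH2Cl2 (−20 to 0 °C) then converts it into methyl 2-azido-3-(2,5-dibromophenyl)-3-(methanesulfonyloxy)propanoate F5. This eliminates in the same flask through its acidic α-hydrogen, under non-hydrolytic conditions, to give the Z-azidoacrylate.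

Further compounds
F1 | step 5 | 4,7-dibromo-3-chloro-1H-indole | Clc1c[nH]c2c(Br)ccc(Br)c12
F2 | step 2 | (2,5-dibromophenyl)hydrazine (purchased) | NNc1cc(Br)ccc1Br
F3 | step 2 | methyl pyruvate (purchased) | COC(=O)C(C)=O
F4 | step 2 | methyl 2-[2-(2,5-dibromophenyl)hydrazinylidene]propanoate (E/Z mixture) | COC(=O)C(C)=NNc1cc(Br)ccc1Br
F5 | step 1 | methyl 2-azido-3-(2,5-dibromophenyl)-3-(methanesulfonyloxy)propanoate (racemic diastereomer mixture) | COC(=O)C(N=[N+]=[N-])C(OS(C)(=O)=O)c1cc(Br)ccc1Br
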